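Atom numbers are those of the isoflavone (O1, C2, C3, C4, C4a, C5–C8, C8a; primed numbers for ring B). Compound numbers are those of the steps below.

## The problem

The target 25 is an isoflavone, a 3-aryl-4H-chromen-4-one, with a fully substituted ring A. C5, C7 and C8 carry hydroxyl groups, C6 a methoxy group and C8a the ring oxygen; C4a is the only ring A carbon bonded to carbon instead of oxygen. Ring B is a 3-hydroxy-4,5-dimethoxyphenyl group on C3. There is no stereocenter, so the difficulty is regiochemistry and the order of events, not control in space. The single methyl ether at C6 must sit between two free phenols. The oxygen on C8a must also be told apart from the oxygen on C5, its counterpart across C4a, because closing ring C through the wrong one would give the 8-methoxy isomer. The free compound contains a 5,8-hydroquinone and a 7,8-catechol and will oxidize to quinones in air, so all four phenols must stay masked until a last, non-oxidizing step; the crowded, acid-sensitive pentaoxygenated arene is also a poor substrate for Lewis-acid acylation. The enabling feature is C4, a carbonyl carbon bonded only to C4a and C3. C4a can carry an iodide between two ether groups, and C3 with C2 can arrive as a 1-arylvinylboron unit that already holds ring B, so C4 itself can be carbon monoxide.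

## Retrosynthesis

**25 from 24.** The four O–benzyl bonds at C5, C7, C8 and C3' are cut. Benzyl is chosen for every phenol because one neutral hydrogenolysis then releases the oxidation-prone polyphenol with no acid, base or oxidant present. The methyl ethers at C6, C4' and C5' are untouched. Isoflavone 24 has the full skeleton, so the forward step only has to spare the C2=C3 bond.

**24 from 23, and 23 from 21.** The C2=C3 double bond is traced back to isoflavanone 23 (dehydrogenation), and the O1–C2 bond of 23 is cut to give enone 21. Cutting O1–C2 rather than O1–C8a keeps all five ring A oxygens in place from the start, at the price of one oxidation. The forward closure is a 6-endo conjugate addition of the C8a phenol 22 to the terminal methylene. It requires that only the C8a oxygen be unmasked, so that oxygen carries a methoxymethyl group (acid-labile) while C5, C7 and C8 carry benzyl groups (acid-stable).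

**21 from 11, 19 and 20.** Both bonds to C4 are cut: C4a–C4 and C4–C3. This gives aryl iodide 11, vinylboronate 19 and carbon monoxide 20, two fragments of similar size plus a one-carbon linchpin. The neighbouring cuts are weaker: Friedel–Crafts acylation at C4a would expose the MOM and benzyl ethers to Lewis acid and still need a separate one-carbon insertion for C2, and an aryllithium–aldehyde–oxidation sequence costs extra steps. The forward reaction must insert carbon monoxide faster than it couples the two partners directly, on a di-ortho-substituted, electron-rich iodide.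

**11 from 10, 9, 6, 5, 3, 2 and 1.** The C–I bond and the C5 O–benzyl bond are cut to phenol 9, whose only free ring carbon (C4a) lies ortho to the free C5 hydroxyl. The C5–O bond of 9 is traced to the C–Br bond of 6, the MOM ether of 6 to phenol 5, and the C8a–O bond of 5 to the formyl carbon of bromoaldehyde 3. Aldehyde 3 comes from 2 by bromination, and 2 from commercial catechol aldehyde 1 by benzylation. Aldehyde 1 already has the C6 methoxy group and the C7 and C8 oxygens in the right order. Its formyl carbon marks C8a, and the ring position para to one ether and ortho to the methoxy group (future C5) is the one most activated toward bromine. The two oxygens are therefore introduced one after the other, which is what allows them different protecting groups.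

**19 from 17 and 18, back to 12.** The C–B bond is cut to enol triflate 17 and diboron 18. Triflate 17 comes from methyl ketone 15, which comes from commercial aldehyde 12 by benzylation (13), methyl addition (14) and oxidation. A methyl aryl ketone can enolize in one direction only, so the boron ends up on the carbon bearing ring B. Hydroboration of the corresponding alkyne would favour the linear isomer, which is why that shorter cut is not used.

## Roads not taken

**Alternative 1:** Ring A is cut at C8–C8a (and, one step earlier, at C4a–C5) and built on a preformed 4-pyranone. Heating cyclobutenone A2 should open the four-membered ring and close the ketene terminus onto the pyranone C2–H carbon, giving chromone A1 with free hydroxyls at C5 and C8, the C6 methoxy group and a tert-butyl ether at C7. A2 would come from adding the metalated form of bromopyranone A4 to the mixed squaric ester A3.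
- Merits: all five ring A oxygens come from squaric acid with no arene functionalization sequence, ring C is already at the chromone oxidation level, and the route is clearly shorter than the chosen one.
- Weak points: a 3-metalated 4-pyranone is a fragile nucleophile on a ring that is itself a conjugate acceptor. A3 offers two carbonyl groups that differ only in a methoxy versus tert-butoxy neighbour, and the wrong addition gives the 7-methoxy-6-tert-butoxy isomer. Closure onto an electron-poor pyranone carbon is less well tested than closure onto an arene. A1 exposes the 5,8-hydroquinone at high temperature and then to the acid needed for tert-butyl removal.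
- Comparison: this road is shorter and more convergent. The chosen plan sets against it unambiguous placement of the C6 methoxy group, phenols that stay masked to the end, and steps that are each standard for their substrate class.

**Alternative 2:** Ring A is cut at C4a–C5 and C8–C8a. Heating cyclobutenone A6 with siloxyalkyne A7 should give, by ring opening, ketene–alkyne cycloaddition, a second ring opening and six-electron closure, phenol A5. In A5 the C5 oxygen is free and the C8a oxygen is silylated.
- Merits: the annulation is regiospecific and delivers the C5/C8a differentiation in a single step, with no reliance on the selectivity of an aromatic bromination. In that respect it is better than steps 2 to 5 of the chosen route.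
- Weak points: it builds only ring A. A5 is the silyl analogue of phenol 9 and would still need iodination, benzylation and the same carbonylative coupling. A6 must itself be made from a squaric ester in several steps and A7 is sensitive, whereas 9 is reached in five conventional steps from commercial 1.
- Comparison: the overall step count would not fall. The chosen plan relies on the electronic bias of 2 for bromination at one site, which is strong, and gains cheap starting material and scalable operations.

**Alternative 3:** Ring C is cut at O1–C8a. (NH4)2Ce(NO3)6 (tetravalent cerium) would oxidize the 5,8-dimethoxy ring of ketone A9 to acylquinone A10, whose side-chain enol oxygen adds to C8a to give chromone A8 as the 5,8-hydroquinone.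
- Merits: the C8a oxygen need not be installed or differentiated, because ring A enters with a C–H at C8a. The chromone oxidation level is reached directly, so the dehydrogenation of step 15 disappears and the route is shorter.
- Weak points: the cerium oxidant must choose the ring A para-dimethoxy pair in the presence of an equally electron-rich trialkoxy ring B and an enolized 1,3-dicarbonyl unit. An ortho-quinone from the C5 and C6 methoxy groups, which would lose the C6 methyl, is a competing outcome. A8 is a free hydroquinone formed in an oxidizing medium, and A9 would need an acylation of a polyalkoxyarene followed by formylation.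
- Comparison: this road wins on step count and avoids the late hydrogenation. The chosen plan sets against it that no oxidant meets a free phenol or the unprotected ring B, and that the C6 methoxy group is never at risk.

Key step: step 13

Remark on the chemistry: compounds 14 and 23 are racemic; the stereocenter of 23 is removed in step 15 and the target has none. Compounds 1, 12, 18 and 20 are taken as purchased.

## Route

Step 1
Reactants: 1 2,3-dihydroxy-4-methoxybenzaldehyde
Product: 2 2,3-bis(benzyloxy)-4-methoxybenzaldehyde
Conditions: BnBr, K2CO3, DMF, 60 °C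
Reagents that add atoms: benzyl bromide, BrCc1ccccc1
Why: Williamson etherification; mild heating alkylates both phenoxides, including the one hydrogen-bonded to the aldehyde, and nothing else in 1 reacts.

Step 2
Reactants: 2 2,3-bis(benzyloxy)-4-methoxybenzaldehyde
Product: 3 2,3-bis(benzyloxy)-5-bromo-4-methoxybenzaldehyde
Conditions: NBS, DMF, rt
Reagents that add atoms: N-bromosuccinimide, O=C1CCC(=O)N1Br
Why: Electrophilic aromatic bromination; the benzaldehyde C5 position (future C5) is para to the C2 ether, ortho to the methoxy group and meta to the formyl group, whereas C6 is ortho to the deactivating formyl group and helped only by the flanked, twisted C3 ether, so bromine should enter at C5.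

Step 3
Reactants: 3 2,3-bis(benzyloxy)-5-bromo-4-methoxybenzaldehyde
Product: 5 2,3-bis(benzyloxy)-5-bromo-4-methoxyphenol, via aryl formate 4 (not isolated)
Conditions: mCPBA, CH2Cl2, 0 °C to rt; NaHCO3 wash; then K2CO3 (cat.), MeOH, rt
Reagents that add atoms: meta-chloroperoxybenzoic acid, OOC(=O)c1cccc(Cl)c1
Why: Baeyer–Villiger (Dakin-type) oxidation; the electron-rich aryl group migrates in preference to hydride to give formate 4, which mild methanolysis cleaves, and the aryl bromide and benzyl ethers are inert to peracid.

Step 4
Reactants: 5 2,3-bis(benzyloxy)-5-bromo-4-methoxyphenol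
Product: 6 2,3-bis(benzyloxy)-5-bromo-4-methoxy-1-(methoxymethoxy)benzene
Conditions: MOMCl, i-Pr2NEt, CH2Cl2, 0 °C to rt
Reagents that add atoms: chloromethyl methyl ether, COCCl
Why: O-alkylation of the phenol with an alpha-chloro ether; this puts the one acid-labile ether on the future C8a oxygen.

Step 5
Reactants: 6 2,3-bis(benzyloxy)-5-bromo-4-methoxy-1-(methoxymethoxy)benzene
Product: 9 3,4-bis(benzyloxy)-2-methoxy-5-(methoxymethoxy)phenol, via aryllithium 7 (not isolated), via lithium aryltrimethoxyborate 8 (not isolated)
Conditions: n-BuLi, THF, −78 °C; B(OMe)3, −78 to 0 °C; then 30% H2O2, aq NaOH, 0 °C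
Reagents that add atoms: hydrogen peroxide, OO
Why: Bromine–lithium exchange at −78 °C outruns any deprotonation; borate formation and alkaline peroxide oxidation (aryl shift from boron to oxygen) turn C–Br into C–OH, and MOM and benzyl ethers tolerate both stages.

Step 6
Reactants: 9 3,4-bis(benzyloxy)-2-methoxy-5-(methoxymethoxy)phenol
Product: 10 3,4-bis(benzyloxy)-6-iodo-2-methoxy-5-(methoxymethoxy)phenol
Conditions: NIS, MeCN, 0 °C, dark
Reagents that add atoms: N-iodosuccinimide, O=C1CCC(=O)N1I
Why: Electrophilic iodination of a phenol; the only unsubstituted ring carbon (future C4a) is ortho to the free hydroxyl, so the site is fixed, and neutral conditions spare the MOM acetal.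

Step 7
Reactants: 10 3,4-bis(benzyloxy)-6-iodo-2-methoxy-5-(methoxymethoxy)phenol
Product: 11 1,2,4-tris(benzyloxy)-5-iodo-3-methoxy-6-(methoxymethoxy)benzene
Conditions: BnBr, K2CO3, DMF, 50 °C
Reagents that add atoms: benzyl bromide, BrCc1ccccc1
Why: Williamson etherification of the hindered iodophenol; it completes the pattern of benzyl on the C5 oxygen and MOM on the C8a oxygen.

Step 8
Reactants: 12 3-hydroxy-4,5-dimethoxybenzaldehyde
Product: 13 3-(benzyloxy)-4,5-dimethoxybenzaldehyde
Conditions: BnBr, K2CO3, DMF, rt
Reagents that add atoms: benzyl bromide, BrCc1ccccc1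
Why: Williamson etherification of the single phenol of ring B.

Step 9
Reactants: 13 3-(benzyloxy)-4,5-dimethoxybenzaldehyde
Product: 14 1-[3-(benzyloxy)-4,5-dimethoxyphenyl]ethan-1-ol (racemic)
Conditions: MeMgBr, THF, 0 °C
Reagents that add atoms: methylmagnesium bromide, C[Mg]Br
Why: Grignard addition to an aromatic aldehyde; the new stereocenter is formed as a racemate and removed in the next step.

Step 10
Reactants: 14 1-[3-(benzyloxy)-4,5-dimethoxyphenyl]ethan-1-ol (racemic)
Product: 15 1-[3-(benzyloxy)-4,5-dimethoxyphenyl]ethan-1-one
Conditions: MnO2, CH2Cl2, rt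
Reagents that add atoms: none
Why: MnO2 oxidation of an electron-rich benzylic alcohol to the aryl methyl ketone; benzyl and methyl ethers are unaffected.

Step 11
Reactants: 15 1-[3-(benzyloxy)-4,5-dimethoxyphenyl]ethan-1-one
Product: 17 1-[3-(benzyloxy)-4,5-dimethoxyphenyl]ethenyl trifluoromethanesulfonate, via potassium enolate 16 (not isolated)
Conditions: KN(SiMe3)2, THF, −78 °C; PhNTf2, −78 to 0 °C
Reagents that add atoms: N-phenylbis(trifluoromethanesulfonimide), O=S(=O)(N(c1ccccc1)S(=O)(=O)C(F)(F)F)C(F)(F)F
Why: Enolate O-sulfonylation; the methyl ketone can enolize only toward the methyl group, so the terminal enol triflate is the sole regioisomer.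

Step 12
Reactants: 17 1-[3-(benzyloxy)-4,5-dimethoxyphenyl]ethenyl trifluoromethanesulfonate; 18 bis(pinacolato)diboron
Product: 19 2-{1-[3-(benzyloxy)-4,5-dimethoxyphenyl]ethenyl}-4,4,5,5-tetramethyl-1,3,2-dioxaborolane
Conditions: PdCl2(PPh3)2 (3 mol%), PPh3 (6 mol%), KOPh, toluene, 50 °C
Reagents that add atoms: none
Why: Miyaura borylation of an alkenyl triflate; the weak phenoxide base activates the diboron without promoting Suzuki coupling of the product with unreacted triflate.

Step 13
Reactants: 11 1,2,4-tris(benzyloxy)-5-iodo-3-methoxy-6-(methoxymethoxy)benzene; 19 2-{1-[3-(benzyloxy)-4,5-dimethoxyphenyl]ethenyl}-4,4,5,5-tetramethyl-1,3,2-dioxaborolane; 20 carbon monoxide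
Product: 21 1-[3,4,6-tris(benzyloxy)-5-methoxy-2-(methoxymethoxy)phenyl]-2-[3-(benzyloxy)-4,5-dimethoxyphenyl]prop-2-en-1-one
Conditions: PdCl2(PPh3)2 (5 mol%), K2CO3, CO (1 atm), anisole, 80 °C
Reagents that add atoms: none
Why: Carbonylative Suzuki–Miyaura coupling: the divalent palladium precatalyst is reduced in situ to zerovalent palladium, which inserts into the C4a–I bond of 11; carbon monoxide then undergoes migratory insertion to an aroylpalladium iodide, the carbonate-activated vinylboronate 19 transmetalates, and reductive elimination forms C4–C3 and returns the catalyst. The closest known reaction type is the three-component coupling of ortho-disubstituted aryl iodides, carbon monoxide and aryl- or alkenylboron reagents to hindered ketones. No ring is closed and no stereocenter is formed. The selectivity needed is ketone formation over direct, carbon-monoxide-free coupling. The two ortho ethers (OMOM and OBn) slow transmetalation at the crowded arylpalladium centre, whereas the electron-rich aryl group migrates readily to bound carbon monoxide and the resulting acyl centre, one atom further from the ring, is open to the boronate. Anhydrous carbonate and moderate temperature should protect the terminal enone of 21 from conjugate addition and polymerization.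

Step 14
Reactants: 21 1-[3,4,6-tris(benzyloxy)-5-methoxy-2-(methoxymethoxy)phenyl]-2-[3-(benzyloxy)-4,5-dimethoxyphenyl]prop-2-en-1-one
Product: 23 5,7,8-tris(benzyloxy)-3-[3-(benzyloxy)-4,5-dimethoxyphenyl]-6-methoxy-2,3-dihydro-4H-chromen-4-one (racemic), via free phenol 22 (not isolated)
Conditions: 3 M aq HCl, THF, 50 °C; NaHCO3 work-up; then Et3N (cat.), CH2Cl2, rt
Reagents that add atoms: none
Why: Acid hydrolysis of the MOM acetal (benzyl ethers are stable) frees only the C8a phenol 22, which closes ring C by 6-endo-trig oxa-Michael addition to the unsubstituted methylene, the classical isoflavanone closure; C3 is formed as a racemate and becomes sp2 in step 15.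

Step 15
Reactants: 23 5,7,8-tris(benzyloxy)-3-[3-(benzyloxy)-4,5-dimethoxyphenyl]-6-methoxy-2,3-dihydro-4H-chromen-4-one (racemic)
Product: 24 5,7,8-tris(benzyloxy)-3-[3-(benzyloxy)-4,5-dimethoxyphenyl]-6-methoxy-4H-chromen-4-one
Conditions: DDQ, 1,4-dioxane, reflux
Reagents that add atoms: none
Why: Quinone dehydrogenation of an isoflavanone to the isoflavone (hydride abstraction from C2 of the enol, then proton loss), driven by formation of the aromatic pyranone; there is no free phenol for DDQ to oxidize and plain benzyl ethers are slow to react with it in the dark.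

Step 16
Reactants: 24 5,7,8-tris(benzyloxy)-3-[3-(benzyloxy)-4,5-dimethoxyphenyl]-6-methoxy-4H-chromen-4-one
Product: 25 5,7,8,3'-tetrahydroxy-6,4',5'-trimethoxyisoflavone
Conditions: H2 (1 atm), 10% Pd/C, EtOAc/MeOH, rt; filtration and concentration under argon
Reagents that add atoms: none
Why: Hydrogenolysis of four aryl benzyl ethers under neutral, reducing conditions; the chromone C2=C3 bond is reduced much more slowly than the benzyl ethers are cleaved, and the air-sensitive hydroquinone–catechol is released without acid, base or oxidant.

## Compound list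

1 | 2,3-dihydroxy-4-methoxybenzaldehyde | COc1ccc(C=O)c(O)c1O | starting material
2 | 2,3-bis(benzyloxy)-4-methoxybenzaldehyde | COc1ccc(C=O)c(OCc2ccccc2)c1OCc1ccccc1 | intermediate
3 | 2,3-bis(benzyloxy)-5-bromo-4-methoxybenzaldehyde | COc1c(Br)cc(C=O)c(OCc2ccccc2)c1OCc1ccccc1 | intermediate
4 | 2,3-bis(benzyloxy)-5-bromo-4-methoxyphenyl formate | COc1c(Br)cc(OC=O)c(OCc2ccccc2)c1OCc1ccccc1 | intermediate
5 | 2,3-bis(benzyloxy)-5-bromo-4-methoxyphenol | COc1c(Br)cc(O)c(OCc2ccccc2)c1OCc1ccccc1 | intermediate
6 | 2,3-bis(benzyloxy)-5-bromo-4-methoxy-1-(methoxymethoxy)benzene | COCOc1cc(Br)c(OC)c(OCc2ccccc2)c1OCc1ccccc1 | intermediate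
7 | [3,4-bis(benzyloxy)-2-methoxy-5-(methoxymethoxy)phenyl]lithium | [Li]c1cc(OCOC)c(OCc2ccccc2)c(OCc2ccccc2)c1OC | intermediate
8 | lithium [3,4-bis(benzyloxy)-2-methoxy-5-(methoxymethoxy)phenyl]trimethoxyborate | [Li+].CO[B-](OC)(OC)c1cc(OCOC)c(OCc2ccccc2)c(OCc2ccccc2)c1OC | intermediate
9 | 3,4-bis(benzyloxy)-2-methoxy-5-(methoxymethoxy)phenol | COCOc1cc(O)c(OC)c(OCc2ccccc2)c1OCc1ccccc1 | intermediate
10 | 3,4-bis(benzyloxy)-6-iodo-2-methoxy-5-(methoxymethoxy)phenol | COCOc1c(I)c(O)c(OC)c(OCc2ccccc2)c1OCc1ccccc1 | intermediate
11 | 1,2,4-tris(benzyloxy)-5-iodo-3-methoxy-6-(methoxymethoxy)benzene | COCOc1c(I)c(OCc2ccccc2)c(OC)c(OCc2ccccc2)c1OCc1ccccc1 | intermediate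
12 | 3-hydroxy-4,5-dimethoxybenzaldehyde | COc1cc(C=O)cc(O)c1OC | starting material
13 | 3-(benzyloxy)-4,5-dimethoxybenzaldehyde | COc1cc(C=O)cc(OCc2ccccc2)c1OC | intermediate
14 | 1-[3-(benzyloxy)-4,5-dimethoxyphenyl]ethan-1-ol (racemic) | COc1cc(C(C)O)cc(OCc2ccccc2)c1OC | intermediate
15 | 1-[3-(benzyloxy)-4,5-dimethoxyphenyl]ethan-1-one | COc1cc(C(C)=O)cc(OCc2ccccc2)c1OC | intermediate
16 | potassium 1-[3-(benzyloxy)-4,5-dimethoxyphenyl]ethen-1-olate | [K+].[O-]C(=C)c1cc(OC)c(OC)c(OCc2ccccc2)c1 | intermediate
17 | 1-[3-(benzyloxy)-4,5-dimethoxyphenyl]ethenyl trifluoromethanesulfonate | COc1cc(C(=C)OS(=O)(=O)C(F)(F)F)cc(OCc2ccccc2)c1OC | intermediate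
18 | bis(pinacolato)diboron | CC1(C)OB(OC1(C)C)B1OC(C)(C)C(C)(C)O1 | starting material
19 | 2-{1-[3-(benzyloxy)-4,5-dimethoxyphenyl]ethenyl}-4,4,5,5-tetramethyl-1,3,2-dioxaborolane | COc1cc(C(=C)B2OC(C)(C)C(C)(C)O2)cc(OCc2ccccc2)c1OC | intermediate
20 | carbon monoxide | [C-]#[O+] | starting material
21 | 1-[3,4,6-tris(benzyloxy)-5-methoxy-2-(methoxymethoxy)phenyl]-2-[3-(benzyloxy)-4,5-dimethoxyphenyl]prop-2-en-1-one | COCOc1c(C(=O)C(=C)c2cc(OCc3ccccc3)c(OC)c(OC)c2)c(OCc2ccccc2)c(OC)c(OCc2ccccc2)c1OCc1ccccc1 | intermediate
22 | 1-[3,4,6-tris(benzyloxy)-2-hydroxy-5-methoxyphenyl]-2-[3-(benzyloxy)-4,5-dimethoxyphenyl]prop-2-en-1-one | COc1cc(C(=C)C(=O)c2c(O)c(OCc3ccccc3)c(OCc3ccccc3)c(OC)c2OCc2ccccc2)cc(OCc2ccccc2)c1OC | intermediate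
23 | 5,7,8-tris(benzyloxy)-3-[3-(benzyloxy)-4,5-dimethoxyphenyl]-6-methoxy-2,3-dihydro-4H-chromen-4-one (racemic) | COc1cc(C2COc3c(OCc4ccccc4)c(OCc4ccccc4)c(OC)c(OCc4ccccc4)c3C2=O)cc(OCc2ccccc2)c1OC | intermediate
24 | 5,7,8-tris(benzyloxy)-3-[3-(benzyloxy)-4,5-dimethoxyphenyl]-6-methoxy-4H-chromen-4-one | COc1cc(-c2coc3c(OCc4ccccc4)c(OCc4ccccc4)c(OC)c(OCc4ccccc4)c3c2=O)cc(OCc2ccccc2)c1OC | intermediate
25 | 5,7,8,3'-tetrahydroxy-6,4',5'-trimethoxyisoflavone | COc1cc(-c2coc3c(O)c(O)c(OC)c(O)c3c2=O)cc(O)c1OC | target

## Step count and risks

Total: 16 steps. Longest linear sequence: 11 steps (steps 1–7, then 13–16). The ring B arm is steps 8–12.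

**Step 13 (key step).** Oxidative addition into the very electron-rich, doubly ortho-substituted C–I bond may be slow, so hydrodeiodination could compete. Transmetalation of the pinacol ester under anhydrous carbonate may lag, so the aroylpalladium intermediate could be lost to hydrolysis. The terminal enone of the product may be consumed by conjugate addition or polymerization at 80 °C. Direct coupling without carbon monoxide is the lesser concern for the steric reasons in the step.
- Fallback, from iodide 11 and triflate 17, returning at enone 21: iodine–lithium exchange on 11 (n-BuLi, THF, −78 °C) and quenching with DMF would give 3,4,6-tris(benzyloxy)-5-methoxy-2-(methoxymethoxy)benzaldehyde F1. A Nozaki–Hiyama–Kishi coupling of F1 with 17 (CrCl2, divalent chromium, with catalytic NiCl2, divalent nickel, in DMF) would give racemic 1-[3,4,6-tris(benzyloxy)-5-methoxy-2-(methoxymethoxy)phenyl]-2-[3-(benzyloxy)-4,5-dimethoxyphenyl]prop-2-en-1-ol F2. Oxidation of this doubly activated alcohol with MnO2 would return 21. C4 then comes from DMF instead of carbon monoxide.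

**Step 6.** The pentaoxygenated phenol may be oxidized toward a quinone by the electrophilic iodine source, or the MOM group may be lost if acid builds up.
- Fallback, from phenol 9, returning at iodide 11: benzylation (BnBr, K2CO3, DMF) would give 1,3,4-tris(benzyloxy)-2-methoxy-5-(methoxymethoxy)benzene F3. Directed ortho-lithiation of its single ring hydrogen, flanked by the MOM and benzyl ethers (n-BuLi, THF, 0 °C), followed by I2, would give 11 without an electrophilic step on a free phenol.

**Step 11 (with step 12).** The alpha-aryl enol triflate of so electron-rich an arene may ionize or hydrolyse back to ketone 15 during isolation, and the derived boronate may protodeboronate during step 12.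
- Fallback, from ketone 15, returning at boronate 19: condensation with 2,4,6-triisopropylbenzenesulfonyl hydrazide would give the (E)-hydrazone N'-{1-[3-(benzyloxy)-4,5-dimethoxyphenyl]ethylidene}-2,4,6-triisopropylbenzenesulfonohydrazide F4. A Shapiro reaction (n-BuLi, 2 equiv, THF, −78 to 0 °C) would generate the 1-arylvinyllithium, which is trapped with 2-isopropoxy-4,4,5,5-tetramethyl-1,3,2-dioxaborolane to give 19. This bypasses 17 and the palladium borylation.

**Step 15.** Hydride abstraction from the hindered 5-benzyloxy isoflavanone may be slow, and prolonged heating with DDQ invites oxidative loss of benzyl ethers.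
- Fallback, from isoflavanone 23, returning at isoflavone 24: soft enolization (Me3SiOTf, Et3N, CH2Cl2), which avoids a free enolate and the ring opening it could trigger, would give {5,7,8-tris(benzyloxy)-3-[3-(benzyloxy)-4,5-dimethoxyphenyl]-6-methoxy-2H-chromen-4-yl}oxy(trimethyl)silane F5. Saegusa–Ito oxidation with Pd(OAc)2 (divalent palladium) in MeCN would give 24.

**Step 16.** Over-reduction of the C2=C3 bond may occur before the last benzyl ether is cleaved, and the product may oxidize in air during work-up.
- Fallback, from 24 directly to 25: Lewis-acid debenzylation with BCl3 and pentamethylbenzene as cation scavenger in CH2Cl2 at −78 °C, which cleaves benzyl ethers in preference to methyl ethers and involves no hydrogen; it makes no new compound (F0).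

## Further compounds

F1 | step 13 | 3,4,6-tris(benzyloxy)-5-methoxy-2-(methoxymethoxy)benzaldehyde | COCOc1c(C=O)c(OCc2ccccc2)c(OC)c(OCc2ccccc2)c1OCc1ccccc1
F2 | step 13 | 1-[3,4,6-tris(benzyloxy)-5-methoxy-2-(methoxymethoxy)phenyl]-2-[3-(benzyloxy)-4,5-dimethoxyphenyl]prop-2-en-1-ol (racemic) | COCOc1c(C(O)C(=C)c2cc(OCc3ccccc3)c(OC)c(OC)c2)c(OCc2ccccc2)c(OC)c(OCc2ccccc2)c1OCc1ccccc1
F3 | step 6 | 1,3,4-tris(benzyloxy)-2-methoxy-5-(methoxymethoxy)benzene | COCOc1cc(OCc2ccccc2)c(OC)c(OCc2ccccc2)c1OCc1ccccc1
F4 | step 11 | (E)-N'-{1-[3-(benzyloxy)-4,5-dimethoxyphenyl]ethylidene}-2,4,6-triisopropylbenzenesulfonohydrazide | C/C(=N\NS(=O)(=O)c1c(C(C)C)cc(C(C)C)cc1C(C)C)c1cc(OC)c(OC)c(OCc2ccccc2)c1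
F5 | step 15 | {5,7,8-tris(benzyloxy)-3-[3-(benzyloxy)-4,5-dimethoxyphenyl]-6-methoxy-2H-chromen-4-yl}oxy(trimethyl)silane | COc1cc(C2=C(O[Si](C)(C)C)c3c(OCc4ccccc4)c(OC)c(OCc4ccccc4)c(OCc4ccccc4)c3OC2)cc(OCc2ccccc2)c1OC
F0 | step 16 | none | none
A1 | alternative 1 | 7-tert-butoxy-5,8-dihydroxy-6-methoxy-3-(3-benzyloxy-4,5-dimethoxyphenyl)chromen-4-one | COc1c(O)c2c(=O)c(-c3cc(OCc4ccccc4)c(OC)c(OC)c3)coc2c(O)c1OC(C)(C)C
A2 | alternative 1 | 2-tert-butoxy-4-hydroxy-3-methoxy-4-{5-[3-(benzyloxy)-4,5-dimethoxyphenyl]-4-oxo-4H-pyran-3-yl}cyclobut-2-en-1-one | COC1=C(OC(C)(C)C)C(=O)C1(O)c1cocc(-c2cc(OCc3ccccc3)c(OC)c(OC)c2)c1=O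
A3 | alternative 1 | 3-tert-butoxy-4-methoxycyclobut-3-ene-1,2-dione | COC1=C(OC(C)(C)C)C(=O)C1=O
A4 | alternative 1 | 3-bromo-5-[3-(benzyloxy)-4,5-dimethoxyphenyl]-4H-pyran-4-one | COc1cc(-c2cocc(Br)c2=O)cc(OCc2ccccc2)c1OC
A5 | alternative 2 | 3,4-bis(benzyloxy)-2-methoxy-5-(triisopropylsilyloxy)phenol | COc1c(O)cc(O[Si](C(C)C)(C(C)C)C(C)C)c(OCc2ccccc2)c1OCc1ccccc1
A6 | alternative 2 | 2,3-bis(benzyloxy)-4-methoxycyclobut-2-en-1-one (racemic) | COC1C(=O)C(OCc2ccccc2)=C1OCc1ccccc1
A7 | alternative 2 | (ethynyloxy)triisopropylsilane | C#CO[Si](C(C)C)(C(C)C)C(C)C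
A8 | alternative 3 | 7-(benzyloxy)-3-[3-(benzyloxy)-4,5-dimethoxyphenyl]-5,8-dihydroxy-6-methoxychromen-4-one | COc1c(OCc2ccccc2)c(O)c2occ(-c3cc(OCc4ccccc4)c(OC)c(OC)c3)c(=O)c2c1O
A9 | alternative 3 | 1-[4-(benzyloxy)-2,3,5-trimethoxyphenyl]-2-[3-(benzyloxy)-4,5-dimethoxyphenyl]-3-hydroxyprop-2-en-1-one | COc1cc(C(=O)C(=CO)c2cc(OCc3ccccc3)c(OC)c(OC)c2)c(OC)c(OC)c1OCc1ccccc1
A10 | alternative 3 | 5-(benzyloxy)-2-{2-[3-(benzyloxy)-4,5-dimethoxyphenyl]-3-hydroxyprop-2-enoyl}-6-methoxycyclohexa-2,5-diene-1,4-dione | COC1=C(OCc2ccccc2)C(=O)C=C(C(=O)C(=CO)c2cc(OCc3ccccc3)c(OC)c(OC)c2)C1=O
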